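At the reading at 10 h, is this flask still turning over, or has its catalyst died?

starting material 0.30 M; reagent 1.00 equiv; free catalyst 2.5 mol%; time 10 h

    catalyst intermediate B + target → spent catalyst (k1 = 1.90 M⁻¹ h⁻¹)
    catalyst intermediate B → by-product + catalyst intermediate C (k2 = 26.0 h⁻¹)
    starting material + free catalyst → catalyst intermediate A (k3 = 5220 M⁻¹ h⁻¹)
    catalyst intermediate C → free catalyst + target (k4 = 15.4 h⁻¹)
    reagent + catalyst intermediate A → catalyst intermediate B (k5 = 72.9 M⁻¹ h⁻¹)

- why nothing more happens at 10 h, or that something still does (it is still moving / all of the starting material has reacted / the reagent has run out first / no working catalyst is left)
- target at 10 h, in percent of the starting material charged

- percent here means starting material units held: one spent catalyst counts as two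
- the reaction counts as stopped when no species that holds the starting material changes by six tenths of a point or more over the second half of the time
- run time (flask): 10 h

Two chemists dispute this flask. The first holds that this is catalyst poisoning by the product: target accumulates, takes catalyst intermediate B out of the round as spent catalyst, and the flask stops with no working catalyst. The second holds that the loss stays partial and that the flask is merely slow.

Let y be target as a fraction of the starting material charge. Catalyst intermediate B can either meet target or go on to by-product, and the odds of capture, k1 times target over k2, grow with y to 0.0219 at full conversion. A flask that reaches y has made y over the loading turnovers, at average odds of half the value reached at y. Spent catalyst, as a fraction of the catalyst charge, is therefore L times y squared. Here L is the poison budget, 0.438, the spent fraction at full conversion.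

The mark on this scale is L of one, where the reckoned spent fraction reaches the whole catalyst charge at full conversion. This flask lies below it, so I reckon that 0.562 of the catalyst charge escapes spent catalyst even at full conversion, and I expect no stop of the first chemist's kind.

The second chemist's pace follows. One round at the charged concentrations lasts 0.150 h, the sum of its four waits, so the turnover number of 40.0 needs 5.99 h at that pace. Reagent and starting material fall, so the two waits that hang on them lengthen, and 10 h is 1.67 times that figure. I expect this flask to be still moving, and I commit to no figure for target.

The forecast, the second chemist's number, says it is still moving with target at 88%, between 85% and 91%, because “conversion changed well over 0.6 points between 5 and 10 h”.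

The simulation gives it is still moving, with target at 89.3%.

In this flask the budget at that target gives 34.9% of the catalyst spent, the table holds 35.0%, and 65% can still turn over, so the poison view keeps, on this reckoning, its region at L of one and above, outside this flask's 0.438. At the reading this flask's reagent, 8.7% of its charge, has a half-life of 2.4 h by its step with catalyst intermediate A, shorter than the 10 h already run. At 4.2 mol% of free catalyst the budget falls to 0.261, which at that neighbour flask's 96.9% target gives 24.5%, and that neighbour flask holds 24.3% spent catalyst.

(The numbers come from no measurement; the run is a simulation.)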